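The route rests on detaching ring A from ring C at its two neighbouring bonds, O1–C8a and C4–C4a. In the key step a 3,5-dioxygenated benzyne, released from an o-silylaryl triflate, inserts into the C(=O)–O bond of a 2-(chromen-8-yl)acrylic acid. The phenoxide so formed closes ring C by oxa-Michael addition, so the complete isoflavanone skeleton arises in one operation from two fragments of similar size. The step exploits the C5 oxygen of ring A: lying next to C4a, it steers the carboxylate oxygen to C8a and the acyl carbon to C4a. C3 is set afterwards by palladium-catalysed decarboxylative asymmetric protonation of the derived allyl enol carbonate.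

Key step: step 10

Assumption: in step 12 the (S)-configured phosphinooxazoline ligand with Meldrum's acid as proton donor is taken to deliver the (R)-ketone. If this pairing favours the (S)-ketone, the (R)-ligand is used with nothing else changed.

Step 1
Reactants: 1 phloroglucinol
Product: 2 3,5-bis(methoxymethoxy)phenol
Conditions: MOMCl (2 equiv), i-Pr2NEt, DMF, 0 °C → rt
Reagents that add atoms: chloromethyl methyl ether, COCCl
Why: Williamson-type O-alkoxymethylation of the threefold-symmetric triphenol, in which only the degree of alkylation needs control, so that limiting the chloride should give the bis-ether, separable from the mono- and tris-ethers.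

Step 2
Reactants: 2 3,5-bis(methoxymethoxy)phenol
Product: 3 3,5-bis(methoxymethoxy)phenyl N-isopropylcarbamate
Conditions: i-PrNCO, Et3N (cat.), CH2Cl2, rt
Reagents that add atoms: isopropyl isocyanate, CC(C)N=C=O
Why: Base-catalysed addition of the phenol to the isocyanate should give the N-monoalkyl carbamate, a directing group for ortho-metalation that can later be removed under mild base.

Step 3
Reactants: 3 3,5-bis(methoxymethoxy)phenyl N-isopropylcarbamate
Product: 6 3,5-bis(methoxymethoxy)-2-(trimethylsilyl)phenyl N-isopropylcarbamate, via N-silyl carbamate 4 (not isolated), via N-silyl ortho-silyl carbamate 5 (not isolated)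
Conditions: TBSOTf, TMEDA, Et2O, 0 °C → rt; n-BuLi, TMEDA, −78 °C; TMSCl, −78 °C → rt; aq. NH4Cl
Reagents that add atoms: chlorotrimethylsilane, C[Si](C)(C)Cl
Why: Directed ortho-metalation, in which in situ N-silylation masks the N–H, lithiation should occur at the position flanked by the carbamate and a methoxymethoxy group (the two such positions are equivalent by symmetry) and silyl chloride traps the aryllithium, the N–Si bond being cleaved on work-up.

Step 4
Reactants: 6 3,5-bis(methoxymethoxy)-2-(trimethylsilyl)phenyl N-isopropylcarbamate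
Product: 8 3,5-bis(methoxymethoxy)-2-(trimethylsilyl)phenyl trifluoromethanesulfonate, via silylphenol 7 (not isolated)
Conditions: DBU, Et2NH, MeCN, 40 °C; then PhNTf2, rt
Reagents that add atoms: N-phenylbis(trifluoromethanesulfonimide), O=S(=O)(N(c1ccccc1)S(=O)(=O)C(F)(F)F)C(F)(F)F
Why: E1cB cleavage of the N-monoalkyl carbamate (the isocyanate is trapped by Et2NH) should free the phenoxide, which is O-triflated in the same flask to give the o-silylaryl triflate aryne precursor.

Step 5
Reactants: 9 2,4-dihydroxyacetophenone
Product: 10 1-[2-hydroxy-4-(methoxymethoxy)phenyl]ethan-1-one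
Conditions: MOMCl, K2CO3, acetone, rt
Reagents that add atoms: chloromethyl methyl ether, COCCl
Why: Williamson-type etherification that should be selective for the 4-hydroxyl group, because the 2-hydroxyl group is tied up in a hydrogen bond to the acetyl carbonyl.

Step 6
Reactants: 10 1-[2-hydroxy-4-(methoxymethoxy)phenyl]ethan-1-one
Product: 11 1-{4-(methoxymethoxy)-2-[(2-methylbut-3-yn-2-yl)oxy]phenyl}ethan-1-one
Conditions: 3-chloro-3-methylbut-1-yne, DBU, CuCl2 (cat.), MeCN, 0 °C → rt
Reagents that add atoms: 3-chloro-3-methylbut-1-yne, C#CC(C)(C)Cl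
Why: Copper-catalysed propargylic etherification, which should O-alkylate even the chelated, hindered phenol with the tertiary propargylic chloride.

Step 7
Reactants: 11 1-{4-(methoxymethoxy)-2-[(2-methylbut-3-yn-2-yl)oxy]phenyl}ethan-1-one
Product: 13 1-[5-(methoxymethoxy)-2,2-dimethyl-2H-chromen-8-yl]ethan-1-one, via allenylphenol 12 (not isolated)
Conditions: PhNEt2, 180 °C
Reagents that add atoms: none
Why: Aromatic propargyl Claisen rearrangement to the only free ortho position (the other carries the acetyl group), followed by tautomerisation, 1,5-hydrogen shift and 6π-oxa-electrocyclisation, should give the 2H-chromene with its oxygen next to the acetyl-bearing carbon.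

Step 8
Reactants: 13 1-[5-(methoxymethoxy)-2,2-dimethyl-2H-chromen-8-yl]ethan-1-one
Product: 14 1-[5-(methoxymethoxy)-2,2-dimethyl-2H-chromen-8-yl]ethenyl trifluoromethanesulfonate
Conditions: KN(SiMe3)2, THF, −78 °C; PhNTf2, −78 → 0 °C
Reagents that add atoms: N-phenylbis(trifluoromethanesulfonimide), O=S(=O)(N(c1ccccc1)S(=O)(=O)C(F)(F)F)C(F)(F)F
Why: Enol triflate formation by O-sulfonylation of the potassium enolate of a methyl ketone with a single enolisable site, the electron-rich product to be used without prolonged storage.

Step 9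
Reactants: 14 1-[5-(methoxymethoxy)-2,2-dimethyl-2H-chromen-8-yl]ethenyl trifluoromethanesulfonate
Product: 16 2-[5-(methoxymethoxy)-2,2-dimethyl-2H-chromen-8-yl]prop-2-enoic acid, via mixed anhydride 15 (not isolated)
Conditions: Pd(OAc)2 (cat.), dppf, KOAc, CO (1 atm), DMF, 60 °C; aqueous work-up
Reagents that add atoms: carbon monoxide, [C-]#[O+]; potassium acetate, CC(=O)[O-].[K+]; water, O (the hydroxyl oxygen comes from acetate or water)
Why: Palladium-catalysed hydroxycarbonylation of the vinyl triflate (oxidative addition, CO insertion, capture of the acylpalladium by acetate, hydrolysis of the mixed anhydride on work-up) should give the 2-arylacrylic acid with the 1,1-disubstituted alkene intact.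

Step 10
Reactants: 8 3,5-bis(methoxymethoxy)-2-(trimethylsilyl)phenyl trifluoromethanesulfonate; 16 2-[5-(methoxymethoxy)-2,2-dimethyl-2H-chromen-8-yl]prop-2-enoic acid
Product: 19 rac-5,7-bis(methoxymethoxy)-3-[5-(methoxymethoxy)-2,2-dimethyl-2H-chromen-8-yl]chroman-4-one, via aryne 17 (not isolated), via o-hydroxyaryl vinyl ketone 18 (not isolated)
Conditions: CsF, THF, 125 °C (sealed tube)
Reagents that add atoms: none
Why: Fluoride attack on silicon in 8 expels triflate to give aryne 17; the caesium carboxylate of 16 adds through oxygen to the aryne carbon meta to the flanking methoxymethoxy group (the future C8a, forming O1–C8a), and the aryl anion left at the future C4a attacks the adjacent ester carbonyl, after which the four-membered alkoxide opens to the o-acylphenoxide (forming C4–C4a), a net insertion of the aryne into the C(=O)–O bond of the acid. The closest known reaction type is the fluoride-promoted C–O addition of carboxylic acids to arynes, which with acrylic acids is known to end in 4-chromanones. The transient benzoxetene closes by 4-exo-trig attack of the aryl anion, and ring C then closes by 6-endo-trig oxa-Michael addition of the phenoxide of 18 to its α-aryl enone. The new stereocenter C3 arises by uncontrolled protonation of the enolate and is racemic at this stage; it is set in step 12. The step needs regioselective addition to the unsymmetrical aryne, which the inductive and distortion effect of the 3-alkoxy group should secure as it does for 3-alkoxybenzynes in general, and it needs acyl transfer to outrun protonation of the aryl anion, which the high temperature and the aprotic medium favour.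

Step 11
Reactants: 19 rac-5,7-bis(methoxymethoxy)-3-[5-(methoxymethoxy)-2,2-dimethyl-2H-chromen-8-yl]chroman-4-one
Product: 20 allyl 5,7-bis(methoxymethoxy)-3-[5-(methoxymethoxy)-2,2-dimethyl-2H-chromen-8-yl]-2H-chromen-4-yl carbonate
Conditions: KN(SiMe3)2, THF, −78 °C; allyl chloroformate, −78 → 0 °C
Reagents that add atoms: allyl chloroformate, C=CCOC(=O)Cl
Why: O-acylation of the hindered, fully substituted potassium enolate by the hard chloroformate should give the allyl enol carbonate, and any C-acylated isomer would enter step 12 through the same palladium enolate.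

Step 12
Reactants: 20 allyl 5,7-bis(methoxymethoxy)-3-[5-(methoxymethoxy)-2,2-dimethyl-2H-chromen-8-yl]-2H-chromen-4-yl carbonate
Product: 21 (3R)-5,7-bis(methoxymethoxy)-3-[5-(methoxymethoxy)-2,2-dimethyl-2H-chromen-8-yl]chroman-4-one
Conditions: Pd2(dba)3 (cat.), (S)-(CF3)3-t-BuPHOX, Meldrum's acid, 1,4-dioxane, 40 °C
Reagents that add atoms: none
Why: Palladium-catalysed decarboxylative asymmetric protonation, in which zerovalent palladium ionises the allyl carbonate, loss of CO2 leaves a ligand-bound palladium enolate, and face-selective proton transfer from Meldrum's acid (which takes up the allyl group) should set C3 as (R) under control of the chiral ligand, the ortho-oxygenated 3-aryl group being of the type that gives the best selectivity and the neutral conditions leaving the new center unenolised.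

Step 13
Reactants: 21 (3R)-5,7-bis(methoxymethoxy)-3-[5-(methoxymethoxy)-2,2-dimethyl-2H-chromen-8-yl]chroman-4-one
Product: 22 (3R)-5,7-dihydroxy-3-(5-hydroxy-2,2-dimethyl-2H-chromen-8-yl)chroman-4-one (target)
Conditions: HCl (2 M), MeOH/THF, rt → 40 °C
Reagents that add atoms: none
Why: Acid-catalysed acetal exchange with methanol should remove the three aryl methoxymethyl ethers, the dilute acid and low temperature being chosen to spare the 2,2-dimethylchromene and to keep acid-catalysed enolisation at C3 slow.

Compound list
1 | phloroglucinol (benzene-1,3,5-triol) | Oc1cc(O)cc(O)c1 | starting material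
2 | 3,5-bis(methoxymethoxy)phenol | COCOc1cc(O)cc(OCOC)c1 | intermediate
3 | 3,5-bis(methoxymethoxy)phenyl N-isopropylcarbamate | COCOc1cc(OCOC)cc(OC(=O)NC(C)C)c1 | intermediate
4 | 3,5-bis(methoxymethoxy)phenyl N-(tert-butyldimethylsilyl)-N-isopropylcarbamate (not isolated) | COCOc1cc(OCOC)cc(OC(=O)N(C(C)C)[Si](C)(C)C(C)(C)C)c1 | intermediate
5 | 3,5-bis(methoxymethoxy)-2-(trimethylsilyl)phenyl N-(tert-butyldimethylsilyl)-N-isopropylcarbamate (not isolated) | COCOc1cc(OCOC)c([Si](C)(C)C)c(OC(=O)N(C(C)C)[Si](C)(C)C(C)(C)C)c1 | intermediate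
6 | 3,5-bis(methoxymethoxy)-2-(trimethylsilyl)phenyl N-isopropylcarbamate | COCOc1cc(OCOC)c([Si](C)(C)C)c(OC(=O)NC(C)C)c1 | intermediate
7 | 3,5-bis(methoxymethoxy)-2-(trimethylsilyl)phenol (not isolated) | COCOc1cc(O)c([Si](C)(C)C)c(OCOC)c1 | intermediate
8 | 3,5-bis(methoxymethoxy)-2-(trimethylsilyl)phenyl trifluoromethanesulfonate | COCOc1cc(OCOC)c([Si](C)(C)C)c(OS(=O)(=O)C(F)(F)F)c1 | intermediate
9 | 2,4-dihydroxyacetophenone | CC(=O)c1ccc(O)cc1O | starting material
10 | 1-[2-hydroxy-4-(methoxymethoxy)phenyl]ethan-1-one | CC(=O)c1ccc(OCOC)cc1O | intermediate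
11 | 1-{4-(methoxymethoxy)-2-[(2-methylbut-3-yn-2-yl)oxy]phenyl}ethan-1-one | CC(=O)c1ccc(OCOC)cc1OC(C)(C)C#C | intermediate
12 | 1-[2-hydroxy-4-(methoxymethoxy)-3-(3-methylbuta-1,2-dien-1-yl)phenyl]ethan-1-one (not isolated) | CC(=O)c1ccc(OCOC)c(C=C=C(C)C)c1O | intermediate
13 | 1-[5-(methoxymethoxy)-2,2-dimethyl-2H-chromen-8-yl]ethan-1-one | CC(=O)c1ccc(OCOC)c2c1OC(C)(C)C=C2 | intermediate
14 | 1-[5-(methoxymethoxy)-2,2-dimethyl-2H-chromen-8-yl]ethenyl trifluoromethanesulfonate | C=C(OS(=O)(=O)C(F)(F)F)c1ccc(OCOC)c2c1OC(C)(C)C=C2 | intermediate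
15 | acetic 2-[5-(methoxymethoxy)-2,2-dimethyl-2H-chromen-8-yl]prop-2-enoic anhydride (not isolated) | C=C(C(=O)OC(C)=O)c1ccc(OCOC)c2c1OC(C)(C)C=C2 | intermediate
16 | 2-[5-(methoxymethoxy)-2,2-dimethyl-2H-chromen-8-yl]prop-2-enoic acid | C=C(C(=O)O)c1ccc(OCOC)c2c1OC(C)(C)C=C2 | intermediate
17 | 3,5-bis(methoxymethoxy)benzyne (not isolated) | COCOC1=CC(OCOC)=CC#C1 | intermediate
18 | 1-[2-hydroxy-4,6-bis(methoxymethoxy)phenyl]-2-[5-(methoxymethoxy)-2,2-dimethyl-2H-chromen-8-yl]prop-2-en-1-one (not isolated) | C=C(C(=O)c1c(O)cc(OCOC)cc1OCOC)c1ccc(OCOC)c2c1OC(C)(C)C=C2 | intermediate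
19 | rac-5,7-bis(methoxymethoxy)-3-[5-(methoxymethoxy)-2,2-dimethyl-2H-chromen-8-yl]chroman-4-one | O=C1C(c2ccc(OCOC)c3c2OC(C)(C)C=C3)COc2cc(OCOC)cc(OCOC)c12 | intermediate
20 | allyl 5,7-bis(methoxymethoxy)-3-[5-(methoxymethoxy)-2,2-dimethyl-2H-chromen-8-yl]-2H-chromen-4-yl carbonate | C=CCOC(=O)OC1=C(c2ccc(OCOC)c3c2OC(C)(C)C=C3)COc2cc(OCOC)cc(OCOC)c12 | intermediate
21 | (3R)-5,7-bis(methoxymethoxy)-3-[5-(methoxymethoxy)-2,2-dimethyl-2H-chromen-8-yl]chroman-4-one | COCOc1ccc([C@@H]2COc3cc(OCOC)cc(OCOC)c3C2=O)c2c1C=CC(C)(C)O2 | intermediate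
22 | (3R)-5,7-dihydroxy-3-(5-hydroxy-2,2-dimethyl-2H-chromen-8-yl)chroman-4-one | CC1(C)C=Cc2c(O)ccc([C@@H]3COc4cc(O)cc(O)c4C3=O)c2O1 | target

Total step count: 13. Longest linear sequence: 9 steps (steps 5 to 13); the aryne precursor branch (steps 1 to 4) joins at step 10.

Steps most likely to fail

Step 10. The aryl anion may be protonated before the 1,3-acyl transfer, so that the reaction stops at simple O-arylation of the acid, or the acrylate may oligomerise at 125 °C. The fallback makes the C4–C4a bond by an anionic ortho-Fries shift in a medium without any proton source. It sets out from 2 and 16. Iodination of 2 ortho to the hydroxyl group (N-iodosuccinimide, CH2Cl2, −20 °C) should give 2-iodo-3,5-bis(methoxymethoxy)phenol F1. Steglich esterification of F1 with acid 16 (DCC, DMAP, CH2Cl2, 0 °C) should give 2-iodo-3,5-bis(methoxymethoxy)phenyl 2-[5-(methoxymethoxy)-2,2-dimethyl-2H-chromen-8-yl]prop-2-enoate F2. Iodine–magnesium exchange (i-PrMgCl·LiCl, THF, −40 °C → rt) should then trigger the 1,3-O→C acyl shift to the magnesium phenoxide of 18, which closes by oxa-Michael addition on warming and rejoins the route at 19.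

Step 12. Proton transfer to the palladium enolate may show poor facial selectivity, or the hindered enol carbonate may ionise sluggishly. The fallback sets out from 19 and sets C3 by reduction under dynamic kinetic resolution. Asymmetric transfer hydrogenation (RuCl[(R,R)-TsDPEN](p-cymene), HCO2H/Et3N, DMF, 40 °C) should give (3R,4R)-5,7-bis(methoxymethoxy)-3-[5-(methoxymethoxy)-2,2-dimethyl-2H-chromen-8-yl]chroman-4-ol F3: hydride is delivered to the carbonyl face as for aryl alkyl ketones, and C3 epimerises rapidly under the basic conditions, so the material funnels into the cis alcohol. Oxidation with Dess–Martin periodinane (NaHCO3, CH2Cl2, 0 °C) should return the ketone without enolisation and rejoins the route at 21.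

Step 13. Acid-catalysed enolisation during removal of the three acetals may erode the configuration at C3. The fallback sets out from 19 and postpones the separation of enantiomers to the end. The same acid treatment (HCl, MeOH/THF, rt → 40 °C) applied to the racemate should give rac-5,7-dihydroxy-3-(5-hydroxy-2,2-dimethyl-2H-chromen-8-yl)chroman-4-one F4. Preparative HPLC on an amylose tris(3,5-dimethylphenylcarbamate) stationary phase under neutral elution should then separate the enantiomers, and the (R)-enantiomer rejoins the route at 22.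

Further compounds
F1 | step 10 | 2-iodo-3,5-bis(methoxymethoxy)phenol | COCOc1cc(O)c(I)c(OCOC)c1
F2 | step 10 | 2-iodo-3,5-bis(methoxymethoxy)phenyl 2-[5-(methoxymethoxy)-2,2-dimethyl-2H-chromen-8-yl]prop-2-enoate | C=C(C(=O)Oc1cc(OCOC)cc(OCOC)c1I)c1ccc(OCOC)c2c1OC(C)(C)C=C2
F3 | step 12 | (3R,4R)-5,7-bis(methoxymethoxy)-3-[5-(methoxymethoxy)-2,2-dimethyl-2H-chromen-8-yl]chroman-4-ol | COCOc1ccc([C@@H]2COc3cc(OCOC)cc(OCOC)c3[C@@H]2O)c2c1C=CC(C)(C)O2
F4 | step 13 | rac-5,7-dihydroxy-3-(5-hydroxy-2,2-dimethyl-2H-chromen-8-yl)chroman-4-one | CC1(C)C=Cc2c(O)ccc(C3COc4cc(O)cc(O)c4C3=O)c2O1
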